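**Retrosynthetic overview**

1. The target (C1 ketone, C2=C3, C4 secondary carbinol, C5 tertiary carbinol, C6 side-chain carbinol) is traced back to the 2-hydroxy-2-(1-hydroxyalkyl)cyclopent-4-ene-1,3-dione 14, whose free C6 hydroxyl delivers hydride to one of the two ring carbonyls and so sets C4 and C5 together.
2. The carbocycle is not made as a five-membered ring: the 4,5-dihydroxycyclopentenone 12 (then oxidised to the dione) arises by ring contraction of the six-membered 6-hydroxy-2H-pyran-3(6H)-one 10, whose ring oxygen is expelled onto C5 while the C4–C5 bond forms.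
3. Pyranone 10 comes from the flat furyl carbinol 9 by Achmatowicz oxidative ring expansion; 9 comes from 2-furyllithium and (S)-2-silyloxyoctadecanal 6, made in three steps from methyl (S)-glycidate and a C15 Grignard reagent (C6 from the chiral pool).
4. Enabling feature: C5 bears oxygen and is flanked by C1 (C=O) and, across C2=C3, by C4 (CH–OH). Thus C1–C2=C3–C4 is a masked (Z)-4-oxo-2-enal and C5–O is the former ring C–O bond of a pyranone lactol. At the dione level C1 and C4 are equivalent and C5 is no stereocentre, so the contraction needs no stereocontrol.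
5. Ring order: furan (O + C1–C4) → pyranone (O + C1–C5) → cyclopentenone (C1–C5).

Key step: step 6

Remark: locants C1–C6 are those of the target; the target is read as the 4,5-cis-diol with the side chain trans to the C4 hydroxyl, (4S,5S,6S); methyl (S)-glycidate, 1-bromopentadecane and furan are taken as commercial.

**Route**

Step 1
Reactants: 1 methyl (2S)-oxirane-2-carboxylate; 2 1-bromopentadecane
Product: 4 methyl (2S)-2-hydroxyoctadecanoate, via pentadecylmagnesium bromide 3 (not isolated)
Conditions: Mg, THF, reflux; then 1, CuBr·SMe2 (10 mol %), THF, −78 → −40 °C; aq NH4Cl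
Reagents that add atoms: none
Why: Copper-catalysed SN2 opening of the glycidic ester at the terminal carbon by the Grignard reagent; the C2 stereocentre (future C6) is not touched and comes from the chiral pool.

Step 2
Reactants: 4 methyl (2S)-2-hydroxyoctadecanoate
Product: 5 methyl (2S)-2-(tert-butyldimethylsilyloxy)octadecanoate
Conditions: TBSCl, imidazole, DMF, rt
Reagents that add atoms: tert-butyldimethylsilyl chloride, CC(C)(C)[Si](C)(C)Cl
Why: Standard silylation of a secondary alcohol; the silyl ether caps O6 so that it can neither add to the enal nor trigger retro-aldol cleavage later.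

Step 3
Reactants: 5 methyl (2S)-2-(tert-butyldimethylsilyloxy)octadecanoate
Product: 6 (2S)-2-(tert-butyldimethylsilyloxy)octadecanal
Conditions: DIBAL-H, CH2Cl2, −78 °C; MeOH, then aq sodium potassium tartrate
Reagents that add atoms: none
Why: Partial reduction of an α-silyloxy ester with DIBAL-H, whose tetrahedral aluminium hemiacetal collapses to the aldehyde only on work-up; the α-stereocentre should survive at low temperature.

Step 4
Reactants: 6 (2S)-2-(tert-butyldimethylsilyloxy)octadecanal; 7 furan
Product: 9 (1RS,2S)-2-(tert-butyldimethylsilyloxy)-1-(furan-2-yl)octadecan-1-ol, via 2-furyllithium 8 (not isolated)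
Conditions: n-BuLi, THF, −78 → 0 °C; then 6, −78 °C; aq NH4Cl at −78 °C
Reagents that add atoms: none
Why: 1,2-Addition of 2-furyllithium to the aldehyde; Felkin–Anh addition should favour one carbinol epimer, but both are carried on because this centre is erased by enolisation in step 6.

Step 5
Reactants: 9 (1RS,2S)-2-(tert-butyldimethylsilyloxy)-1-(furan-2-yl)octadecan-1-ol
Product: 10 6-hydroxy-2-[(1S)-1-(tert-butyldimethylsilyloxy)heptadecyl]-2H-pyran-3(6H)-one (all four C2/C6 stereoisomers)
Conditions: NBS, NaHCO3, THF/H2O (4:1), 0 °C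
Reagents that add atoms: water, O
Why: Achmatowicz rearrangement: bromonium-induced oxidation of the furan to the cis-enedione, which the carbinol oxygen captures as the six-membered lactol; the ring stereocentres form as a mixture that converges in step 6.

Step 6
Reactants: 10 6-hydroxy-2-[(1S)-1-(tert-butyldimethylsilyloxy)heptadecyl]-2H-pyran-3(6H)-one
Product: 12 4,5-dihydroxy-5-[(1S)-1-(tert-butyldimethylsilyloxy)heptadecyl]cyclopent-2-en-1-one (mixture of C4/C5 diastereomers), via ring-opened (2Z)-keto-enal 11 (not isolated)
Conditions: Et3N, DMF, rt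
Reagents that add atoms: none
Why: Et3N opens the lactol to the (2Z)-4-oxo-enal 11 and enolises its α-hydroxy ketone toward C5; the enediolate carbon C5 then adds to the C4 aldehyde, so the ring oxygen of 10 ends as the C5 hydroxyl and the six-membered oxacycle contracts to the five-membered carbocycle. The closest known reaction type is the amine-mediated isomerisation of 2-substituted 6-hydroxy-2H-pyran-3(6H)-ones to 4,5-dihydroxycyclopent-2-enones. The ring closes by a 5-(enolendo)-exo-trig aldol addition, geometrically akin to the conrotatory 4π closure of the Piancatelli rearrangement. C4 and C5 form under substrate control (the 4,5-trans diol is expected to prevail), but neither needs control because step 7 oxidises C4 and makes C5 non-stereogenic, while C6 is not enolisable in 10 or 12 and should keep its configuration. The step needs chemoselectivity for C–C bond formation over β-elimination of the C6 oxygen, retro-aldol and oxa-Michael pathways. The silyl ether on O6 (poor leaving group, no free alkoxide) and the mild amine base secure it.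

Step 7
Reactants: 12 4,5-dihydroxy-5-[(1S)-1-(tert-butyldimethylsilyloxy)heptadecyl]cyclopent-2-en-1-one
Product: 13 2-hydroxy-2-[(1S)-1-(tert-butyldimethylsilyloxy)heptadecyl]cyclopent-4-ene-1,3-dione
Conditions: IBX, DMSO, rt
Reagents that add atoms: none
Why: Oxidation of the secondary allylic alcohol by pentavalent iodine (IBX does not cleave vicinal diols and leaves the tertiary alcohol alone); all C4/C5 diastereomers converge on one dione in which C1 and C4 are equivalent.

Step 8
Reactants: 13 2-hydroxy-2-[(1S)-1-(tert-butyldimethylsilyloxy)heptadecyl]cyclopent-4-ene-1,3-dione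
Product: 14 2-hydroxy-2-[(1S)-1-hydroxyheptadecyl]cyclopent-4-ene-1,3-dione
Conditions: 48% aq HF, MeCN, 0 °C → rt
Reagents that add atoms: none
Why: Acidic fluoride cleavage of the silyl ether, chosen because a basic fluoride source could trigger retro-aldol fragmentation of the β-hydroxy-1,3-dione.

Step 9
Reactants: 14 2-hydroxy-2-[(1S)-1-hydroxyheptadecyl]cyclopent-4-ene-1,3-dione
Product: 15 (4S,5S)-4,5-dihydroxy-5-[(1S)-1-hydroxyheptadecyl]cyclopent-2-en-1-one
Conditions: Me4NBH(OAc)3 (3 equiv), MeCN/AcOH (1:1), −35 °C; aq sodium potassium tartrate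
Reagents that add atoms: none
Why: Evans–Saksena reduction: the acetoxyborohydride bound to the C6 hydroxyl delivers hydride through a six-membered chair to a ring carbonyl on the face that carries C6, so the new C4 hydroxyl is cis to the C5 hydroxyl. Only delivery to the carbonyl that gives the 1,3-anti (4S,6S) diol keeps the C16 chain equatorial in that chair, which fixes C5 as S.

**Compound list**

1 | methyl (2S)-oxirane-2-carboxylate (methyl (S)-glycidate) | COC(=O)[C@@H]1CO1 | starting material
2 | 1-bromopentadecane | CCCCCCCCCCCCCCCBr | starting material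
3 | pentadecylmagnesium bromide | CCCCCCCCCCCCCCC[Mg]Br | intermediate
4 | methyl (2S)-2-hydroxyoctadecanoate | CCCCCCCCCCCCCCCC[C@H](O)C(=O)OC | intermediate
5 | methyl (2S)-2-(tert-butyldimethylsilyloxy)octadecanoate | CCCCCCCCCCCCCCCC[C@H](O[Si](C)(C)C(C)(C)C)C(=O)OC | intermediate
6 | (2S)-2-(tert-butyldimethylsilyloxy)octadecanal | CCCCCCCCCCCCCCCC[C@H](O[Si](C)(C)C(C)(C)C)C=O | intermediate
7 | furan | c1ccoc1 | starting material
8 | 2-furyllithium | [Li]c1ccco1 | intermediate
9 | (1RS,2S)-2-(tert-butyldimethylsilyloxy)-1-(furan-2-yl)octadecan-1-ol (both C1 epimers) | CCCCCCCCCCCCCCCC[C@H](O[Si](C)(C)C(C)(C)C)C(O)c1ccco1 | intermediate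
10 | 6-hydroxy-2-[(1S)-1-(tert-butyldimethylsilyloxy)heptadecyl]-2H-pyran-3(6H)-one (C2/C6 mixture) | CCCCCCCCCCCCCCCC[C@H](O[Si](C)(C)C(C)(C)C)C1OC(O)C=CC1=O | intermediate
11 | (2Z,6S)-6-(tert-butyldimethylsilyloxy)-5-hydroxy-4-oxodocos-2-enal | CCCCCCCCCCCCCCCC[C@H](O[Si](C)(C)C(C)(C)C)C(O)C(=O)/C=C\C=O | intermediate
12 | 4,5-dihydroxy-5-[(1S)-1-(tert-butyldimethylsilyloxy)heptadecyl]cyclopent-2-en-1-one (C4/C5 mixture) | CCCCCCCCCCCCCCCC[C@H](O[Si](C)(C)C(C)(C)C)C1(O)C(O)C=CC1=O | intermediate
13 | 2-hydroxy-2-[(1S)-1-(tert-butyldimethylsilyloxy)heptadecyl]cyclopent-4-ene-1,3-dione | CCCCCCCCCCCCCCCC[C@H](O[Si](C)(C)C(C)(C)C)C1(O)C(=O)C=CC1=O | intermediate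
14 | 2-hydroxy-2-[(1S)-1-hydroxyheptadecyl]cyclopent-4-ene-1,3-dione | CCCCCCCCCCCCCCCC[C@H](O)C1(O)C(=O)C=CC1=O | intermediate
15 | (4S,5S)-4,5-dihydroxy-5-[(1S)-1-hydroxyheptadecyl]cyclopent-2-en-1-one | CCCCCCCCCCCCCCCC[C@H](O)[C@@]1(O)C(=O)C=C[C@@H]1O | target

**Step count and risks**

Total step count: 9. Longest linear sequence: 9 steps (from 1).

Steps most likely to fail:

1. Step 9. The borohydride may exchange onto the tertiary C5 hydroxyl or be chelated by the C5/C6 diol, so that hydride reaches the wrong face or the wrong carbonyl; a second directed delivery may also reduce the remaining enone. Fallback (a silicon-tethered hydride that only the secondary O6 can carry): 14 is silylated with chlorodiisopropylsilane and imidazole in CH2Cl2 at 0 °C to give 2-[(1S)-1-(diisopropylsilyloxy)heptadecyl]-2-hydroxycyclopent-4-ene-1,3-dione F1. SnCl4 in CH2Cl2 at −78 °C should then effect the anti-selective intramolecular hydrosilylation of the β-carbonyl through the same chair, giving the bridged diisopropylsilylene derivative of the target F2. HF·pyridine in THF releases 15, where the fallback rejoins the route.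

2. Step 6. β-Elimination of the C6 silanolate from the enediolate, an α-ketol transposition that would make C6 enolisable, or slow enolisation at the hindered C2–H may lower the yield or the configurational purity at C6. Fallback (protecting-group-free contraction, with chemoselectivity supplied later by the oxidant): 9 is desilylated with Bu4NF in THF to (1RS,2S)-1-(furan-2-yl)octadecane-1,2-diol F3. Achmatowicz rearrangement (NBS, NaHCO3, THF/H2O, 0 °C) gives 6-hydroxy-2-[(1S)-1-hydroxyheptadecyl]-2H-pyran-3(6H)-one F4. Et3N in DMF contracts it, now through an enediolate whose C6 oxygen is no leaving group, to 4,5-dihydroxy-5-[(1S)-1-hydroxyheptadecyl]cyclopent-2-en-1-one F5 (C4/C5 mixture). Activated MnO2 in CH2Cl2 oxidises only the allylic C4 hydroxyl and gives 14, where the fallback rejoins the route.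

3. Step 4. The basic organolithium may enolise the α-silyloxy aldehyde (erosion of the C6 configuration), and the silyl group may migrate within the lithium alkoxide before the quench. Fallback (acylation then reduction instead of aldehyde addition): ester 5 is converted with MeNH(OMe)·HCl and i-PrMgCl in THF at −20 °C into (2S)-2-(tert-butyldimethylsilyloxy)-N-methoxy-N-methyloctadecanamide F6. 2-Furyllithium 8 gives (2S)-2-(tert-butyldimethylsilyloxy)-1-(furan-2-yl)octadecan-1-one F7 through the stable chelated adduct. NaBH4 in MeOH at 0 °C reduces it to 9, where the fallback rejoins the route.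

**Further compounds**

F1 | step 9 | 2-[(1S)-1-(diisopropylsilyloxy)heptadecyl]-2-hydroxycyclopent-4-ene-1,3-dione | CCCCCCCCCCCCCCCC[C@H](O[SiH](C(C)C)C(C)C)C1(O)C(=O)C=CC1=O
F2 | step 9 | O4,O6-diisopropylsilylene derivative of (4S,5S)-4,5-dihydroxy-5-[(1S)-1-hydroxyheptadecyl]cyclopent-2-en-1-one | CCCCCCCCCCCCCCCC[C@H](O2)[C@@]1(O)C(=O)C=C[C@@H]1O[Si]2(C(C)C)C(C)C
F3 | step 6 | (1RS,2S)-1-(furan-2-yl)octadecane-1,2-diol | CCCCCCCCCCCCCCCC[C@H](O)C(O)c1ccco1
F4 | step 6 | 6-hydroxy-2-[(1S)-1-hydroxyheptadecyl]-2H-pyran-3(6H)-one (C2/C6 mixture) | CCCCCCCCCCCCCCCC[C@H](O)C1OC(O)C=CC1=O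
F5 | step 6 | 4,5-dihydroxy-5-[(1S)-1-hydroxyheptadecyl]cyclopent-2-en-1-one (C4/C5 mixture) | CCCCCCCCCCCCCCCC[C@H](O)C1(O)C(O)C=CC1=O
F6 | step 4 | (2S)-2-(tert-butyldimethylsilyloxy)-N-methoxy-N-methyloctadecanamide | CCCCCCCCCCCCCCCC[C@H](O[Si](C)(C)C(C)(C)C)C(=O)N(C)OC
F7 | step 4 | (2S)-2-(tert-butyldimethylsilyloxy)-1-(furan-2-yl)octadecan-1-one | CCCCCCCCCCCCCCCC[C@H](O[Si](C)(C)C(C)(C)C)C(=O)c1ccco1
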